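**Retrosynthetic overview**

- The route rests on the butenolide ring (O1, C2 carbonyl, C3 bearing CH3, C4, C5H2). C4 lies between the C5H2–O1 unit and the methylated C3, so the ring is the cyclised form of 2-methylbuta-2,3-dienoic acid with C4 as the central allene carbon.
- Last disconnection: the saturated C14–C15 bond comes from hydrogenation of the chain alkene of 14.
- Key disconnection: O1–C5 (ring closure) and C4–C16 (chain attachment) are formed in one palladium-catalysed step from allenoic acid 13 and the secondary allylic chloride 11.
- Chloride 11 comes from allylic alcohol 10, made from aldehyde 8 and vinylmagnesium bromide. The chain and the (S)-C2 centre come from (S)-propylene oxide and the Grignard reagent of 11-bromoundec-1-ene.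
- Ring order: there is only one ring, and it is closed in step 8 at the moment it is joined to the chain.

Key step: step 8

Assumption: the configuration at C14 of 10 and 11 and the E/Z ratio of 14 do not matter, because C14 becomes sp2 in step 8 and the C14=C15 bond is saturated in step 9. Both are therefore carried as mixtures.

**Route**

Step 1
Reactants: 1 11-bromoundec-1-ene; 2 (S)-propylene oxide
Product: 4 (S)-tetradec-13-en-2-ol, via undec-10-en-1-ylmagnesium bromide 3 (not isolated)
Conditions: Mg, THF, 25 to 50 °C; then CuI (10 mol%), 2 (1.5 equiv), THF, −30 to 0 °C; sat. aq. NH4Cl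
Reagents that add atoms: magnesium, [Mg] (carried only in intermediate 3; no magnesium remains in 4)
Why: Copper-catalysed SN2 opening of the terminal epoxide by the primary Grignard reagent takes place at the unsubstituted CH2, so the C–O bond at the stereocentre is never broken and the (S) configuration of 2 passes unchanged into C2 of 4.

Step 2
Reactants: 4 (S)-tetradec-13-en-2-ol
Product: 5 (S)-tetradec-13-en-2-yl acetate
Conditions: Ac2O, pyridine, DMAP (cat.), CH2Cl2, 0 °C to rt
Reagents that add atoms: acetic anhydride, CC(=O)OC(C)=O
Why: DMAP-catalysed acylation (nucleophilic acyl substitution) of the secondary alcohol installs the acetate of the target without touching any bond at the stereocentre, and this ester is the only protecting group the route needs.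

Step 3
Reactants: 5 (S)-tetradec-13-en-2-yl acetate
Product: 7 (S)-14-hydroxytetradecan-2-yl acetate, via B-alkyl-9-borabicyclononane 6 (not isolated)
Conditions: 9-BBN, THF, 0 °C to rt; then NaBO3·4H2O, H2O, rt
Reagents that add atoms: 9-borabicyclo[3.3.1]nonane, B1C2CCCC1CCC2 (boron carried only in intermediate 6); sodium perborate, [Na+].[O-]OB=O (oxygen of the new hydroxyl)
Why: Anti-Markovnikov hydroboration of the terminal alkene with the bulky 9-BBN places boron on C14 and leaves the ester alone, and oxidation of the C–B bond with mildly basic perborate should give the primary alcohol without hydrolysing the acetate.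

Step 4
Reactants: 7 (S)-14-hydroxytetradecan-2-yl acetate
Product: 8 (S)-14-oxotetradecan-2-yl acetate
Conditions: TEMPO (10 mol%), PhI(OAc)2, CH2Cl2, rt
Reagents that add atoms: none
Why: TEMPO-catalysed oxidation with PhI(OAc)2 as terminal oxidant (oxoammonium oxidation) stops at the aldehyde under non-aqueous, near-neutral conditions that spare the acetate and cannot epimerise C2.

Step 5
Reactants: 8 (S)-14-oxotetradecan-2-yl acetate; 9 vinylmagnesium bromide
Product: 10 (2S)-14-hydroxyhexadec-15-en-2-yl acetate (mixture of C14 epimers)
Conditions: 9 (1.1 equiv), THF, −78 °C, 30 min; sat. aq. NH4Cl at −78 °C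
Reagents that add atoms: none
Why: Grignard 1,2-addition to the aldehyde is far faster at −78 °C than attack on the remote secondary acetate, so one equivalent of 9 should give the allylic alcohol, whose new C14 centre forms without control and needs none because C14 becomes sp2 in step 8.

Step 6
Reactants: 10 (2S)-14-hydroxyhexadec-15-en-2-yl acetate
Product: 11 (2S)-14-chlorohexadec-15-en-2-yl acetate (mixture of C14 epimers)
Conditions: PPh3 (1.2 equiv), hexachloroacetone (excess), CH2Cl2, 0 °C, 30 min; filtered cold through neutral alumina and used at once
Reagents that add atoms: hexachloroacetone, O=C(C(Cl)(Cl)Cl)C(Cl)(Cl)Cl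
Why: Appel-type deoxychlorination with PPh3/hexachloroacetone goes through an alkoxyphosphonium chloride that collapses by direct SN2 displacement at C14 under cold, neutral and fast conditions, the known way to turn alk-1-en-3-ols into 3-chloroalk-1-enes with little allylic transposition, and the inversion at C14 is irrelevant for an epimer mixture.

Step 7
Reactants: 12 ethyl 2-methylbuta-2,3-dienoate
Product: 13 2-methylbuta-2,3-dienoic acid
Conditions: LiOH·H2O, THF/H2O, 0 °C to rt; then 1 M HCl to pH 2
Reagents that add atoms: lithium hydroxide, [Li+].[OH-]
Why: Saponification of the ethyl ester (acyl substitution by hydroxide) at low temperature gives the free allenoic acid, and the fully substituted C2 blocks base-induced isomerisation of the allene to a conjugated 2-alkynoate.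

Step 8
Reactants: 13 2-methylbuta-2,3-dienoic acid; 11 (2S)-14-chlorohexadec-15-en-2-yl acetate
Product: 14 (2S,14E)-16-(4-methyl-5-oxo-2,5-dihydrofuran-3-yl)hexadec-14-en-2-yl acetate
Conditions: PdCl2 (5 mol%), N,N-dimethylacetamide, 25 °C; 11 kept concentrated (about 1 M), 13 (3 equiv) added slowly over several hours, no base
Reagents that add atoms: none
Why: Divalent palladium (PdCl2) binds the terminal C=C of allenoic acid 13 and the carboxyl oxygen attacks the CH2 terminus anti to the metal, closing the butenolide ring in a 5-endo-trig mode (O1–C5 bond) and leaving a vinyl C4–Pd bond on the former central allene carbon. That C4–Pd bond inserts the vinyl group of 11 with carbon going to the terminal CH2 (C16) and palladium to C15, and β-chloride elimination from C14 then releases the C14=C15 alkene and returns PdCl2 without any change of oxidation state. The closest known reaction type is the PdCl2-catalysed coupling–cyclisation of 2,3-allenoic acids with allylic halides in N,N-dimethylacetamide, applied here to a longer secondary allylic chloride. No stereocentre is created: C14 of 11 becomes sp2 so its epimers converge, the alkene geometry (E expected) is erased in step 9, and the remote (S)-C2 acetate is a spectator. The step needs oxygen attack at the allene terminus (secured because only that closure gives the five-membered lactone, which puts the 2-methyl group on C3) and carbon delivery to C16 ahead of any allylic transposition of 11 (secured by the unhindered CH2 terminus and by chloride lying β to palladium only after that mode of insertion). Protonolysis of the C4–Pd bond by the HCl formed is held back by keeping 11 concentrated, by using no base (which would instead give the allyl ester) and by feeding 13 slowly in excess.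

Step 9
Reactants: 14 (2S,14E)-16-(4-methyl-5-oxo-2,5-dihydrofuran-3-yl)hexadec-14-en-2-yl acetate
Product: 15 (2S)-16-(4-methyl-5-oxo-2,5-dihydrofuran-3-yl)hexadecan-2-yl acetate (CNP0377863.1)
Conditions: H2 (1 atm), RhCl(PPh3)3 (10 mol%), toluene/EtOH 1:1, rt
Reagents that add atoms: none
Why: Homogeneous hydrogenation with RhCl(PPh3)3 discriminates strongly by alkene substitution, so the 1,2-disubstituted C14=C15 bond should be saturated while the tetrasubstituted conjugated ring alkene, the allylic lactone C5–O1 bond and the C2 stereocentre stay untouched, giving the target.

**Compound list**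

1 | 11-bromoundec-1-ene | C=CCCCCCCCCCBr | starting material
2 | (S)-propylene oxide | C[C@H]1CO1 | starting material
3 | undec-10-en-1-ylmagnesium bromide | C=CCCCCCCCCC[Mg]Br | intermediate
4 | (S)-tetradec-13-en-2-ol | C[C@H](O)CCCCCCCCCCC=C | intermediate
5 | (S)-tetradec-13-en-2-yl acetate | CC(=O)O[C@@H](C)CCCCCCCCCCC=C | intermediate
6 | (S)-14-(9-borabicyclo[3.3.1]nonan-9-yl)tetradecan-2-yl acetate | CC(=O)O[C@@H](C)CCCCCCCCCCCCB1C2CCCC1CCC2 | intermediate
7 | (S)-14-hydroxytetradecan-2-yl acetate | CC(=O)O[C@@H](C)CCCCCCCCCCCCO | intermediate
8 | (S)-14-oxotetradecan-2-yl acetate | CC(=O)O[C@@H](C)CCCCCCCCCCCC=O | intermediate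
9 | vinylmagnesium bromide | C=C[Mg]Br | starting material
10 | (2S)-14-hydroxyhexadec-15-en-2-yl acetate, C14 epimer mixture | CC(=O)O[C@@H](C)CCCCCCCCCCCC(O)C=C | intermediate
11 | (2S)-14-chlorohexadec-15-en-2-yl acetate, C14 epimer mixture | CC(=O)O[C@@H](C)CCCCCCCCCCCC(Cl)C=C | intermediate
12 | ethyl 2-methylbuta-2,3-dienoate | CCOC(=O)C(C)=C=C | starting material
13 | 2-methylbuta-2,3-dienoic acid | C=C=C(C)C(=O)O | intermediate
14 | (2S,14E)-16-(4-methyl-5-oxo-2,5-dihydrofuran-3-yl)hexadec-14-en-2-yl acetate | CC(=O)O[C@@H](C)CCCCCCCCCCC/C=C/CC1=C(C)C(=O)OC1 | intermediate
15 | (2S)-16-(4-methyl-5-oxo-2,5-dihydrofuran-3-yl)hexadecan-2-yl acetate | CC(=O)O[C@@H](C)CCCCCCCCCCCCCCC1=C(C)C(=O)OC1 | target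

**Step count**

Total steps: 9. Longest linear sequence: 8 (steps 1 to 6, then 8 and 9); step 7 is a one-step side branch.

**Steps most likely to fail**

Step 8. The C4–Pd intermediate may be protonated by the HCl that the reaction forms before it meets the hindered olefin of 11, and PdCl2 may shift the chloride of 11 to the chain terminus before insertion, so that a branched isomer is formed. The fallback runs the same coupling–cyclisation in its best-established form, with a simple allyl halide, and joins the chain afterwards by olefin metathesis. It sets out from aldehyde 8 and acid 13. Wittig methylenation of 8 (Ph3PCH3Br, KN(SiMe3)2, THF, −78 to 0 °C) should give (S)-pentadec-14-en-2-yl acetate F1. Acid 13 and allyl bromide (5 equiv) with PdCl2 (5 mol%) in N,N-dimethylacetamide at 25 °C should give 4-allyl-3-methylfuran-2(5H)-one F2. Cross-metathesis of F1 with F2 (second-generation Grubbs catalyst, RuCl2(=CHPh)(PCy3)(H2IMes), CH2Cl2, 40 °C) should then give 14 as an E/Z mixture with loss of ethylene, and the route is rejoined at 14 before step 9.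

Step 6. Ionisation of the alkoxyphosphonium salt, or handling of the labile secondary chloride, may lead to allylic transposition to the primary (E)-chloride, which would end as the branched coupling product in step 8. The fallback makes the chloride by a sequence in which the allylic shift is the wanted pathway, setting out from aldehyde 8 and bypassing steps 5 and 6. Wittig olefination of 8 with Ph3P=CHCHO (toluene, 80 °C) should give (2S,14E)-16-oxohexadec-14-en-2-yl acetate F3. Luche reduction (NaBH4, CeCl3·7H2O, MeOH, 0 °C) should give (2S,14E)-16-hydroxyhexadec-14-en-2-yl acetate F4. Thionyl chloride in dilute Et2O at 0 °C should convert F4 through its chlorosulfite, by internal return with allylic shift (SNi′), into the 3-chloroalk-1-ene 11, where the route is rejoined.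

Step 5. The Grignard reagent may also add to the acetate carbonyl (loss of the acetate or over-addition), or may enolise the aldehyde. The fallback replaces the magnesium nucleophile with an organochromium one in a Nozaki–Hiyama–Kishi vinylation: 8, vinyl bromide, CrCl2 (4 equiv) and NiCl2 (1 mol%) in DMF at rt. Vinylchromium species add to aldehydes and do not touch esters. This sets out from 8 and returns directly at 10, with no new compound on the way.

**Further compounds**

F1 | step 8 | (S)-pentadec-14-en-2-yl acetate | CC(=O)O[C@@H](C)CCCCCCCCCCCC=C
F2 | step 8 | 4-allyl-3-methylfuran-2(5H)-one | C=CCC1=C(C)C(=O)OC1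
F3 | step 6 | (2S,14E)-16-oxohexadec-14-en-2-yl acetate | CC(=O)O[C@@H](C)CCCCCCCCCCC/C=C/C=O
F4 | step 6 | (2S,14E)-16-hydroxyhexadec-14-en-2-yl acetate | CC(=O)O[C@@H](C)CCCCCCCCCCC/C=C/CO
F0 | step 5 | none | none
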